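**Amounts first.** I started from the amounts charged and the amounts read.

the same everywhere: starting material 0.10 M

| flask | reagent | second substrate | third substrate | temperature | remark | time |
|---|---|---|---|---|---|---|
| Monday's | 1.1 equiv | 1 equiv | 0.50 equiv | 105 °C | run made earlier |  |
| Saturday's | 1.1 equiv | 1 equiv | 2 equiv | 125 °C | run made earlier |  |
| blue | 1.10 equiv | 1.00 equiv | 1.00 equiv | 140 °C |  | 20 min |
| green | 1.10 equiv | 1.00 equiv | 1.00 equiv | 110 °C |  | 20 min |

- Monday's (time / min: target / %, starting material / %): 15.0: 19.1, 76.4; 30.0: 22.2, 68.9; 50.0: 22.2, 63.5; 60.0: 21.1, 62.9; 80.0: 19.6, 60.2; 120: 16.2, 56.8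
- Saturday's (time / min: target / %, starting material / %): 2.00: 15.2, 83.9; 6.00: 21.6, 72.9; 12.0: 21.8, 66.6; 15.0: 21.0, 65.5; 25.0: 17.9, 61.7; 30.0: 17.0, 60.5; 40.0: 14.9, 58.1

(scatter of a reading: 0.3 percentage points)

- the analysis behind the earlier runs scatters by 0.3 percentage points, standard deviation

* the flask with the highest amount of target, in percent of the starting material charged ("all alike" if they lie within 1.5 percentage points) (blue / green / all alike)
* final target, as a percentage of the starting material charged, in blue
* final target, as a percentage of the starting material charged, in green

**Late pairs.** Late in Monday's run, target fell 3.4 percentage points while starting material fell 3.4 points. Dividing one rate by the other removes time. The ratio read 1.00 there and 0.875 late in Saturday's run. I took this to mean that each target lost takes one starting material with it. So I took half the sum of starting material lost and target present as a count of the target ever made, and called this the harvest.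

**Slowing rate.** Over the first 15.0 min, Monday's harvest grew by 0.0142 min⁻¹ of the charge. Between 15.0 min and 30.0 min it grew by 0.00353 min⁻¹, a slowing by a factor of 4.02. Average starting material fell between those two spans by a factor of 1.21, less than that, so I blamed the reagent's decline for the rest. Monday's harvest read 29.7% at 80.0 min and 29.7% at 120 min. Harvest divided by reagent charged is the reagent share 27.0%. Saturday's run, with 2 equiv of third substrate against 0.50 equiv and 125 °C against 105 °C, read 25.8% at 40.0 min.

**My expectation.** I expected a harvest near 29.7% in both flasks, with target below it.

**The forecast.** It named green as highest, with blue at 14% and green at 21.5%. It put blue “well past the peak”.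

**The result.** Blue gave 17.3% and green 22.0%, so green led.

    starting material + target → side product (k = 0.00180 M⁻¹ s⁻¹, Ea = 71.0 kJ mol⁻¹)
    reagent + target → over-reaction product (k = 0.00400 M⁻¹ s⁻¹, Ea = 93.0 kJ mol⁻¹)
    third substrate + reagent → third product (k = 0.00240 M⁻¹ s⁻¹, Ea = 82.0 kJ mol⁻¹)
    starting material + reagent → target (k = 0.00700 M⁻¹ s⁻¹, Ea = 88.0 kJ mol⁻¹)
    second substrate + reagent → second product (k = 0.0200 M⁻¹ s⁻¹, Ea = 69.0 kJ mol⁻¹)
    (constants at 110 °C)

In blue the reagent, the limiting reagent, stood at 0%, and blue's share came to 30.4%, above Monday's. Blue's neighbour, charged with 2.50 equiv of second substrate, also ended with reagent at 0%. The neighbour lost less starting material than blue, leaving 70.6%. The neighbour's share was 17.1%, lower than blue's. The neighbour's target ended at 8.23%.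

(All runs were generated by integration with made-up constants; noise was put on by code.)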